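Percent of the substrate charged is the unit to reckon in, and the fraction to watch is the one that never arrives, not the one made. Violet is the asked flask, followed so far; the grey run differs from it in reagent. Substrate is the limiting reagent, 0.050 M against 0.200 M of reagent in violet.

| setting | violet | grey | flask |
|---|---|---|---|
| substrate | 0.050 M | 0.050 M | 0.050 M |
| reagent | 0.20 M | 0.13 M | 0.200 M |
| initiator | 7.5 mM | 7.5 mM | 7.5 mM |
| remark | the very flask that is asked about, followed so far | run made earlier |  |
| time |  |  | 8.0 min |

- violet (time / min: product / %, substrate / %): 0.200: 17, 79; 0.667: 52, 48; 1.00: 72, 23; 1.50: 87, 6; 2.50: 92, 0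
- grey (time / min: product / %, substrate / %): 0.667: 35, 62; 1.33: 59, 30; 2.50: 89, 1; 4.00: 91, 2; 8.00: 90, 0

(each reading ± 2 percentage points)

1. the product standing at 8.0 min, as a percentage of the substrate charged
2. amount of product if the flask were left three thousand times as long, in percent of the substrate charged

- the analysis behind the earlier runs scatters by 2 percentage points, standard deviation
- a reading or a percentage of product counts all its forms, free or not

The odd thing: at 2.50 min violet shows substrate at 0% and product at 92%, so the substrate is gone, yet 8.00% of it is not product, against a scatter of 2 percentage points. Grey's last three readings average a shortfall share of 10.0%. Early on, substrate falls along a nearly straight line, and violet's slope is 1.45 times grey's, close to the reagent ratio of 1.54. So the speed follows c(reagent). Assume the loss keeps a pace of its own: the shortfall share then grows with the time consumption takes, and falls as 1/c(reagent). The two runs give 14.5 mM for the loss constant, the shortfall share times c(reagent). For violet I reckon 92.8% product, and I hold that for the long wait because grey stays flat from 2.50 min to 8.00 min, though no reading reaches that far.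

The forecast says 91% and 91%, a little under my figure; its level comes from the plateau readings of both runs, “92 in violet, and 89, 91, 90 in grey, averaging about 91”.

    2 chain carrier → ended chains B (k = 1.30 × 10⁸ M⁻¹ s⁻¹)
    substrate + initiating radical ⇌ chain carrier (K = 39000 M⁻¹, k = 1.10 × 10⁵ M⁻¹ s⁻¹)
    initiator → 2 initiating radical (k = 0.00400 s⁻¹)
    2 initiating radical → ended chains A (k = 8.10 × 10⁷ M⁻¹ s⁻¹)
    crystals ⇌ product, rate k5*(cs5 - [product]) while solid is left; crystals form when [product] > cs5 (solubility = 29.0 mM, k = 0.360 s⁻¹)
    reagent + chain carrier → product + initiating radical (k = 7700 M⁻¹ s⁻¹)

The flask gives 93.5% at the asked time and 93.5% for the long wait; its shortfall stands as ended chains B, 6.47% with each counted as two, so its loss constant reads 13.0 mM. Product stands at 93.5% at 80.0 min. The neighbour with 0.050 M of reagent keeps 7.12% substrate at its end, so the loss constant gives it a share of 29.0% and 65.9% product; that neighbour stands at 67.7%.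

(The numbers in the tables come from a simulation from invented constants; the scatter is artificial.)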